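3 questions stood, and I had 4 runs to answer them from.

| setting | theta | delta | gamma | alpha | beta |
|---|---|---|---|---|---|
| substrate | 120 mM | 48.0 mM | 180 mM | 120 mM | 120 mM |
| coupling partner | 132 mM | 60.0 mM | 132 mM | 132 mM | 132 mM |
| free catalyst | 12.0 mM | 12.0 mM | 12.0 mM | 24.0 mM | 78.0 mM |
| time |  |  |  |  | 21 h |

- theta run (time / h: [substrate] / mM): 1.2: 111.6; 3.6: 100.9; 6.9: 92.0; 11: 86.3; 16: 82.9; 21: 82.4
- delta run (time / h: [substrate] / mM): 1.2: 46.3; 3.6: 43.3; 6.9: 42.2; 11: 40.6; 16: 39.7; 21: 39.0
- gamma run (time / h: [substrate] / mM): 1.2: 168.3; 3.6: 152.5; 6.9: 140.7; 11: 133.7; 16: 129.4; 21: 128.3
- alpha run (time / h: [substrate] / mM): 1.2: 109.0; 3.6: 93.6; 6.9: 82.9; 11: 75.4; 16: 71.7; 21: 69.5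

(each reading ± 0.4 mM)

* apparent order in [substrate] of the starting rate, round the charge of the theta run (the rate where two percent of its substrate have turned into product) (one fixed amount of product, the same in the runs compared)
* apparent order in [coupling partner] of the starting rate, round the charge of the theta run (the rate where two percent of its substrate have turned into product)
* substrate in the beta run at 21 h, as a share of the substrate charged

- Overall: substrate + coupling partner -> product, with free catalyst as catalyst.
- Constant volume, constant temperature.
- "The second partner" is coupling partner.
- An order is taken over about fifteen percent of the charge, up and down.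

To compare flasks with different charges, I integrated 1/(c(substrate)·c(coupling partner)) over the product made, so that time dropped out of the reckoning. Each mole of product was booked against one mole of each partner. I call the result the ledger clock:

clock = ln[(c(coupling partner)/c(substrate) now) / (the same ratio at charge)] / (coupling partner charged − substrate charged)

The ledger clock of the theta flask at 21 h, read from its last reading, was 3.39 M⁻¹. At the same time gamma read 3.30 M⁻¹ and delta 3.76 M⁻¹. These three share a catalyst charge of 12.0 mM but differ widely in their other charges, so I took the starting orders in both partners to lie near one.

The alpha flask, with twice the catalyst of theta, read 5.33 M⁻¹, which is 1.57 times the theta clock. That is a catalyst power of 0.654. A reservoir of catalyst gives a power of 0.5 at high charge, so for beta I took the mean of the two: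

power = 0.577

beta clock = theta clock × (catalyst ratio)^power = 9.98 M⁻¹

Substrate was the smaller charge in beta, at 120 mM against 132 mM of coupling partner, so I kept the ledger in substrate. Its ledger for 21 h closed like this:

substrate charged: 120 mM

left in the flask: 50.0 mM, or 41.7% of the charge

booked to product: 70.0 mM

The forecast gave 1.03 for the substrate order, 1.03 for the coupling partner order and 43% for beta, which is higher than my share. Its ground for the orders was “So the reaction looks first order in each partner”.

The flask gave 1.1, 1.1 and 41.7%.

    2 free catalyst ⇌ catalyst dimer, settled at all times (252.0 M⁻¹)
    free catalyst + substrate + coupling partner → product + free catalyst (121.3 M⁻² h⁻¹)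
    coupling partner → lost reagent (0.08748 h⁻¹)
    free catalyst → spent catalyst (0.1346 h⁻¹)

In the beta flask, product formed while free catalyst, in fast balance with catalyst dimer, turned into spent catalyst and coupling partner turned into lost reagent, and the ledger clock reached 9.96 M⁻¹ at 21 h, which is 2.94 times the theta clock and a catalyst power of 0.576. The same steps ran in the gamma flask, where substrate was charged above coupling partner; its clock at a quarter of the substrate turned was 2.69 M⁻¹, a value the theta readings pass at 9.61 h, and gamma itself reached that quarter at 9.99 h.

All runs stem from a simulated flask for an exercise, and the scatter is random.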